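Per litre of solution, each unit of product in this scheme is paid for with one unit of reagent, and the next run of this flask hangs on that: charge more reagent, charge more catalyst, or allow more time.

substrate 10 mM; reagent 0.900 equiv; free catalyst 2 mol%; time 30 min

    substrate + free catalyst → catalyst intermediate A (k1 = 310 M⁻¹ s⁻¹)
    reagent + catalyst intermediate A → catalyst intermediate B (k2 = 80 M⁻¹ s⁻¹)
    catalyst intermediate B → free catalyst + product (k3 = 1.5 s⁻¹)
    crystals ⇌ product, rate k4*(cs4 - [product]) while solid is left; crystals form when [product] > cs4 (cs4 = 4.5 mM, k4 = 0.26 s⁻¹)

- for product the crystals are counted in
- as a solid, counted per litre of solution: crystals
- run time (flask): 30 min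

* the product and crystals together standing at 30 min, as a percentage of the substrate charged
* concentration of product in solution at 30 min, in percent of saturation

By hand, the balance of reagent is written first, since its charge is smaller than the substrate's. Reagent passes into catalyst intermediate B, which falls apart to free catalyst and one product:

c(reagent) + c(catalyst intermediate B) + c(product) + c(crystals) = 0.900 equiv × 10 mM = 9.00 mM

This sum is the reagent ceiling, the most product and crystals that the limiting reagent can pay for. Whether the flask reaches it in time is judged from the reagent's lifetime with the catalyst sitting as catalyst intermediate A:

1 / (80 M⁻¹ s⁻¹ × 0.200 mM) = 1.04 min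

That is far shorter than the run, so this reckoning puts the flask at 90.0% of the substrate. The ceiling is also higher than the solubility, and exchange with the crystals takes about 3.85 s, far shorter than the run. Dissolved product should therefore stand at 4.5 mM, with 4.50 mM as crystals. On this reckoning the next run gains from reagent, not from time or catalyst.

The forecast gives the same figures, 90% and 100%, with the reagent “used up within a few minutes”.

The simulation gives 90.0% and 100%.

In this flask product and crystals stop at the ceiling, 90.0%, because the reagent is depleted, 0% of it standing at 30.0 min. The same run without that depletion reaches 100%, while ten times the time leaves 90.0%. The forecast's 90% would be off by 5 points at 0.850 equiv or 0.950 equiv of reagent, or with the time cut to 4.04 min.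

In the neighbour charged with 0.230 equiv of reagent, the ceiling falls to 2.30 mM, or 23.0%, lower than the solubility. That neighbour gives 23.0%, with crystals at 0%.

The numbers of this flask are made up; the result is computed.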